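**Assumption:** the target is the free bisphenol with the configuration as drawn, (3R,4R,5R)-oxolane. The aryl and benzyl groups are cis, and the methyl is trans to both. The enantiomer of the Ru-BINAP catalyst and the anti-Prelog ketoreductase that give this configuration are assumed to be identifiable by small-scale screening.

## Retrosynthetic overview
1. The target comes from global debenzylation of the dibenzyl THF 24. The THF ring is closed last, by 5-exo-tet displacement of a primary tosylate by the C7 benzylic alkoxide, so C7 is retained.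
2. The C7 carbinol comes from ketoreductase reduction of an aryl ketone. The ketone comes from addition of ArMgBr to a Weinreb amide made by opening a trans-3-methyl-4-benzyl-γ-butyrolactone.
3. The γ-butyrolactone is formed first. C8 (Me) is set by trans-selective enolate methylation of the β-benzyl lactone.
4. The β-benzyl lactone comes from chemoselective reduction of the methyl ester of a half-ester that is made by Ru-catalysed asymmetric hydrogenation (C8′, the first stereocenter). That half-ester comes from Stobbe condensation of O-benzyl syringaldehyde with dimethyl succinate.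
5. Ring order: lactone (opened again later), then THF last.

## Route

**Step 1**
Reactants: 1 syringaldehyde (4-hydroxy-3,5-dimethoxybenzaldehyde); 2 benzyl bromide
Product: 3, 4-(benzyloxy)-3,5-dimethoxybenzaldehyde
Conditions: K2CO3, DMF, rt, 12 h
Reagents that add atoms: benzyl bromide (2), BrCc1ccccc1
Why: Williamson O-benzylation masks the phenol for the later Grignard, hydride and base steps.

**Step 2**
Reactants: 4 4-bromo-2-methoxyphenol; 2 benzyl bromide
Product: 5, 1-(benzyloxy)-4-bromo-2-methoxybenzene
Conditions: K2CO3, acetone, reflux, 8 h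
Reagents that add atoms: benzyl bromide (2), BrCc1ccccc1
Why: the same O-benzylation gives a Grignard precursor that carries the guaiacyl ring with its phenol protected.

**Step 3**
Reactants: 3; 6 dimethyl succinate
Product: 7, (E)-4-[4-(benzyloxy)-3,5-dimethoxyphenyl]-3-(methoxycarbonyl)but-3-enoic acid
Conditions: KOtBu (2 equiv), tBuOH, reflux, 3 h; then 1 M HCl
Reagents that add atoms: none (the succinate is the reactant)
Why: Stobbe condensation proceeds through a paraconic lactone whose E1cB opening gives the E-alkene. The conjugated methyl ester is retained and the free acid sits on CH2.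

**Step 4**
Reactants: 7
Product: 8, (R)-4-[4-(benzyloxy)-3,5-dimethoxyphenyl]-3-(methoxycarbonyl)butanoic acid (C8′ of the target numbering)
Conditions: H2 (50 bar), Ru(OAc)2[(S)-BINAP] (1 mol%), MeOH, 50 °C, 24 h
Reagents that add atoms: none (H2 adds only H)
Why: carboxyl-directed Ru-catalysed asymmetric hydrogenation of the trisubstituted alkene sets C8′ as (R) (C8′ becomes C4 of the oxolane). This is the first stereocenter.

**Step 5**
Reactants: 8
Product: 9, (R)-3-{[4-(benzyloxy)-3,5-dimethoxyphenyl]methyl}-4-hydroxybutanoic acid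
Conditions: LiBH4 (3 equiv), THF, 0 → 65 °C, 6 h; then 1 M HCl
Reagents that add atoms: none (hydride only)
Why: the acid is deprotonated at once to a lithium carboxylate that LiBH4 does not reduce, so only the methyl ester on C8′ is reduced to CH2OH (chemoselective hydride reduction). This puts the future C9′–O on the carbon next to C8′. No stereocenter is touched.

**Step 6**
Reactants: 9
Product: 10, (4R)-4-{[4-(benzyloxy)-3,5-dimethoxyphenyl]methyl}oxolan-2-one
Conditions: TsOH·H2O (5 mol%), toluene, 4 Å MS, rt → 40 °C, 4 h
Reagents that add atoms: none (intramolecular; water is lost)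
Why: acid-catalysed lactonisation of a γ-hydroxy acid gives the β-benzyl-γ-butyrolactone, the substrate for C8 alkylation.

**Step 7**
Reactants: 10; 11 iodomethane
Product: 12, (3R,4R)-4-{[4-(benzyloxy)-3,5-dimethoxyphenyl]methyl}-3-methyloxolan-2-one
Conditions: LiHMDS (1.1 equiv), THF, −78 °C, 1 h; then MeI (1.5 equiv), −78 → −40 °C
Reagents that add atoms: iodomethane (11), CI
Why: the lactone enolate is alkylated anti to the adjacent 4-benzyl group (enolate alkylation under substrate control), giving the 3,4-trans product. This sets C8 (R) with Me trans to the benzyl group, as in the target.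

**Step 8**
Reactants: 12; 13 N,O-dimethylhydroxylamine (as its HCl salt)
Product: 14, (2R,3R)-3-{[4-(benzyloxy)-3,5-dimethoxyphenyl]methyl}-4-hydroxy-N-methoxy-N,2-dimethylbutanamide
Conditions: MeNH(OMe)·HCl, AlMe3 (2 M in hexanes), CH2Cl2, 0 °C → rt, 4 h; then Rochelle salt
Reagents that add atoms: N,O-dimethylhydroxylamine (13), CNOC
Why: Weinreb-type Al-amide aminolysis opens the lactone under mild, non-epimerising conditions. The former lactone carbonyl becomes the Weinreb amide, which is later converted to the C7 ketone.

**Step 9**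
Reactants: 14; 15 TBSCl
Product: 16, (2R,3R)-4-(tert-butyldimethylsilyloxy)-3-{[4-(benzyloxy)-3,5-dimethoxyphenyl]methyl}-N-methoxy-N,2-dimethylbutanamide
Conditions: TBSCl (1.2 equiv), imidazole, DMF, rt, 6 h
Reagents that add atoms: TBSCl (15), CC(C)(C)[Si](C)(C)Cl
Why: silylation of the primary OH prevents Grignard quenching and re-lactonisation in the coupling step.

**Step 10**
Reactants: 5; 17 magnesium turnings
Product: 18, 4-(benzyloxy)-3-methoxyphenylmagnesium bromide (about 0.5 M in THF, used immediately)
Conditions: Mg (1.3 equiv), I2 (cat.), THF, 50 °C, 2 h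
Reagents that add atoms: magnesium (17), [Mg]
Why: oxidative insertion of Mg into the aryl C–Br bond (Grignard formation); the aryl benzyl ether and methyl ether are inert to these conditions.

**Step 11**
Reactants: 16; 18 (2.5 equiv)
Product: 19, (2R,3R)-1-[4-(benzyloxy)-3-methoxyphenyl]-3-{[4-(benzyloxy)-3,5-dimethoxyphenyl]methyl}-4-(tert-butyldimethylsilyloxy)-2-methylbutan-1-one
Conditions: THF, 0 °C → rt, 3 h; then sat. aq. NH4Cl
Reagents that add atoms: 4-(benzyloxy)-3-methoxyphenylmagnesium bromide (18), COc1cc([Mg]Br)ccc1OCc1ccccc1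
Why: Weinreb ketone synthesis stops at the chelated tetrahedral intermediate, so only one aryl group adds and no tertiary alcohol forms. This installs the C7 carbonyl with C8 and C8′ untouched. The OTBS is γ to the carbonyl, so no elimination occurs.

**Step 12**
Reactants: 19
Product: 20, (2R,3R)-1-[4-(benzyloxy)-3-methoxyphenyl]-3-{[4-(benzyloxy)-3,5-dimethoxyphenyl]methyl}-4-hydroxy-2-methylbutan-1-one
Conditions: TBAF (1.5 equiv), AcOH (1.5 equiv), THF, 0 °C → rt, 4 h
Reagents that add atoms: none (fluoride removes the silyl group)
Why: AcOH-buffered fluoride desilylation avoids base-mediated epimerisation at the ketone α-carbon (C8). The free primary OH gives a more polar, enzyme-compatible substrate, and the aryl ketone stays open-chain.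

**Step 13**
Reactants: 20
Product: 21, (1R,2R,3R)-1-[4-(benzyloxy)-3-methoxyphenyl]-3-{[4-(benzyloxy)-3,5-dimethoxyphenyl]methyl}-2-methylbutane-1,4-diol
Conditions: anti-Prelog NADPH-dependent ketoreductase (KRED, Lactobacillus kefir-type), NADP+ (1 mM), iPrOH (20% v/v, cofactor recycling), DMSO (10% v/v), 100 mM KPi pH 7.0, 30 °C, 24–48 h
Reagents that add atoms: none (the cofactor supplies hydride only)
Why: enzyme-catalysed enantiofacial reduction (ketoreductase, oxidoreductase class) delivers hydride to the Si face of the ketone, setting C7 as (R) so that Ar ends up trans to Me as required. The enzyme pocket controls the face, and pH 7 does not epimerise C8.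

**Step 14**
Reactants: 21; 22 p-toluenesulfonyl chloride
Product: 23, primary tosylate, (2R,3R,4R)-4-[4-(benzyloxy)-3-methoxyphenyl]-2-{[4-(benzyloxy)-3,5-dimethoxyphenyl]methyl}-4-hydroxy-3-methylbutyl 4-methylbenzenesulfonate
Conditions: TsCl (1.05 equiv), Et3N, Me3N·HCl (cat.), CH2Cl2, 0 °C, 12 h
Reagents that add atoms: TsCl (22), Cc1ccc(cc1)S(=O)(=O)Cl
Why: sulfonylation is selective for the unhindered primary OH over the hindered secondary benzylic OH. No stereocenter is touched.

**Step 15**
Reactants: 23
Product: 24, (2R,3R,4R)-2-[4-(benzyloxy)-3-methoxyphenyl]-4-{[4-(benzyloxy)-3,5-dimethoxyphenyl]methyl}-3-methyloxolane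
Conditions: NaH (2 equiv), THF, 0 °C → rt, 3 h
Reagents that add atoms: none (TsO− is lost)
Why: the benzylic alkoxide displaces the primary tosylate in an intramolecular Williamson ether synthesis (5-exo-tet). No bond to C7 is broken, so its configuration is retained and the 2,3-trans-3,4-trans THF forms.

**Step 16**
Reactants: 24
Product: 25, target, 2,6-dimethoxy-4-{[(3R,4R,5R)-5-(4-hydroxy-3-methoxyphenyl)-4-methyloxolan-3-yl]methyl}phenol
Conditions: H2 (1 atm), 10% Pd/C, EtOAc/MeOH 1:1, rt, 1–3 h (monitor closely)
Reagents that add atoms: none (hydrogenolysis releases toluene)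
Why: hydrogenolysis of the two aryl benzyl ethers frees both phenols. The mild, short conditions leave the benzylic THF C–O bond and the stereocenters intact.

## Compound list
1 | syringaldehyde | COc1cc(C=O)cc(OC)c1O | starting material
2 | benzyl bromide | BrCc1ccccc1 | starting material (reagent)
3 | 4-(benzyloxy)-3,5-dimethoxybenzaldehyde | COc1cc(C=O)cc(OC)c1OCc1ccccc1 | intermediate
4 | 4-bromo-2-methoxyphenol | COc1cc(Br)ccc1O | starting material
5 | 1-(benzyloxy)-4-bromo-2-methoxybenzene | COc1cc(Br)ccc1OCc1ccccc1 | intermediate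
6 | dimethyl succinate | COC(=O)CCC(=O)OC | starting material
7 | (E)-Stobbe half-ester | COC(=O)/C(CC(=O)O)=C/c1cc(OC)c(OCc2ccccc2)c(OC)c1 | intermediate
8 | (R)-hydrogenated half-ester | COC(=O)[C@H](Cc1cc(OC)c(OCc2ccccc2)c(OC)c1)CC(=O)O | intermediate
9 | (R)-γ-hydroxy acid | OC(=O)C[C@@H](Cc1cc(OC)c(OCc2ccccc2)c(OC)c1)CO | intermediate
10 | (4R)-β-benzyl lactone | O=C1OC[C@H](Cc2cc(OC)c(OCc3ccccc3)c(OC)c2)C1 | intermediate
11 | iodomethane | CI | starting material (reagent)
12 | (3R,4R)-3-methyl-4-benzyl lactone | O=C1OC[C@H](Cc2cc(OC)c(OCc3ccccc3)c(OC)c2)[C@H]1C | intermediate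
13 | N,O-dimethylhydroxylamine | CNOC | starting material (reagent)
14 | hydroxy Weinreb amide | OC[C@H](Cc1cc(OC)c(OCc2ccccc2)c(OC)c1)[C@@H](C)C(=O)N(C)OC | intermediate
15 | tert-butyldimethylsilyl chloride | CC(C)(C)[Si](C)(C)Cl | starting material (reagent)
16 | TBS-protected Weinreb amide | CC(C)(C)[Si](C)(C)OC[C@H](Cc1cc(OC)c(OCc2ccccc2)c(OC)c1)[C@@H](C)C(=O)N(C)OC | intermediate
17 | magnesium | [Mg] | starting material (reagent)
18 | 4-(benzyloxy)-3-methoxyphenylmagnesium bromide | COc1cc([Mg]Br)ccc1OCc1ccccc1 | intermediate
19 | TBS-protected aryl ketone | CC(C)(C)[Si](C)(C)OC[C@H](Cc1cc(OC)c(OCc2ccccc2)c(OC)c1)[C@@H](C)C(=O)c1ccc(OCc2ccccc2)c(OC)c1 | intermediate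
20 | hydroxy ketone | OC[C@H](Cc1cc(OC)c(OCc2ccccc2)c(OC)c1)[C@@H](C)C(=O)c1ccc(OCc2ccccc2)c(OC)c1 | intermediate
21 | (1R,2R,3R)-diol | OC[C@H](Cc1cc(OC)c(OCc2ccccc2)c(OC)c1)[C@@H](C)[C@@H](O)c1ccc(OCc2ccccc2)c(OC)c1 | intermediate
22 | p-toluenesulfonyl chloride | Cc1ccc(cc1)S(=O)(=O)Cl | starting material (reagent)
23 | primary tosylate | Cc1ccc(cc1)S(=O)(=O)OC[C@H](Cc1cc(OC)c(OCc2ccccc2)c(OC)c1)[C@@H](C)[C@@H](O)c1ccc(OCc2ccccc2)c(OC)c1 | intermediate
24 | dibenzyl-protected THF | COc1cc([C@@H]2OC[C@H](Cc3cc(OC)c(OCc4ccccc4)c(OC)c3)[C@H]2C)ccc1OCc1ccccc1 | intermediate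
25 | target | COc1cc([C@@H]2OC[C@H](Cc3cc(OC)c(O)c(OC)c3)[C@H]2C)ccc1O | target

## Totals
Total steps: 16. Longest linear sequence: 14 steps, from syringaldehyde (Steps 1, 3–9, 11–16). Steps 2 and 10 form a parallel branch that makes the Grignard reagent and joins at Step 11.

## Three steps most likely to fail
1. **Step 13 (ketoreductase).** The large, lipophilic ketone may show low activity or the wrong facial selectivity. Fallback: chemical catalyst-controlled reduction of 20 by Noyori–Ikariya Ru-TsDPEN transfer hydrogenation or CBS reduction, using the catalyst enantiomer that sets C7 as (R). Any 7-epimer is then corrected by p-nitrobenzoate Mitsunobu inversion and hydrolysis.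
2. **Step 5 (LiBH4 reduction of the ester in the presence of the carboxylate).** It could be slow, or could reduce the wrong carbonyl. Fallback: protect the free acid of 8 as its tert-butyl ester (Boc2O, DMAP, tBuOH), reduce the methyl ester selectively with LiBH4, then remove the tBu group with TFA, which also lactonises to 10.
3. **Step 16 (debenzylation).** The benzylic THF C–O bond, activated by the p-alkoxyaryl group, may be hydrogenolysed over Pd. Fallback: non-hydrogenolytic cleavage of the aryl benzyl ethers with BCl3 and pentamethylbenzene in CH2Cl2 at −78 °C.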